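The closed, stirred vessel held D and Z, and D could leave by coupling with Z or by turning into J.

- larch: D 0.50 mM; Z 0.500 mM; time 2.5 s
- ash: D 0.50 mM; Z 1.20 mM; time 2.5 s

    D + Z → L + X (k1 = 902 L mol⁻¹ s⁻¹)
    D ⇌ J (K2 = 12.2, k2 = 0.217 s⁻¹)
    L → G (k3 = 2.29 × 10⁻⁴ s⁻¹)

- which of these there is most of at the end, counted by the D in it, larch (L / D)
- which of these there is most of at the end, counted by the D in it, ash (L / D)
- amount of the one of these that there is most of at the end, in percent of the D charged, larch
- amount of the one of these that there is most of at the end, in percent of the D charged, ash

I asked first who took D. Coupling uses D in proportion to Z, and the forward step to J does not depend on Z. So the two run equally fast at one level of Z, the forward rate constant of the step to J over the rate constant of the coupling, 0.241 mM. I called this the crossing level. Z divided by it is the selectivity factor between L and J. Larch started at 2.08 times this level and ash at 4.99 times, so coupling led in both at the start.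

But Z falls as it couples, so I asked which level to use. I guessed that coupling would take 0.5 of the D charged. That put the middle level of Z at 0.375 mM in larch and 1.07 mM in ash, both still above the crossing.

Then I asked how much D would be gone. I dropped the way back from J, since K2 is 12.2. I also dropped the loss of L, whose half-life of 50.4 min is far longer than 2.5 s. In this reckoning D decayed at 0.555 s⁻¹ in larch and 1.19 s⁻¹ in ash. My estimate of D at the end was 25.0 % in larch and 5.15 % in ash. The coupling's share of the loss put my estimate of L at 45.7 % in larch and 77.5 % in ash. So I expected L to lead D in larch and in ash.

The forecast named L for larch at 49 % and L for ash at 75 %, holding that “the Z excess in ash tilts that competition further toward L”. It stood above my larch figure and below my ash figure.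

The flask gave L in larch at 45.1 %, with D at 26.8 %, and L in ash at 75.1 %, with D at 7.41 %. At the end of larch, Z stood at 0.274 mM, just above the crossing level, and coupling used D 1.1 times as fast as the forward step to J, down from 2.1 at the start. The neighbour of larch charged with 0.20 mM of Z began below the crossing level and ended with 21.1 % of the D charged as L against 35.2 % as J.

The numbers come from no measurement, and the outcome is calculated.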